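## Analysis of the target

Vitisinol B (28) is a dibenzo-fused cycloheptane. Its seven-membered ring is made of the three methines Ca, Cd and C3 plus two neighbouring carbons of ring A (C4, C3a) and two of ring B (C1, C2). Ring A is also the benzo ring of a 2-aryl-2,3-dihydrobenzofuran (O1, C2, C3, C3a, C7a), so C3 belongs to both the carbocycle and the heterocycle. Ca carries ring E (5-formyl-2-hydroxyphenyl); Cd and C2 each carry a 4-hydroxyphenyl group. There are four stereocentres, C2 (S), C3 (S), Ca (R) and Cd (S). The C2 aryl group and ring B at C3 are trans on the dihydrofuran, and ring E at Ca and the aryl group at Cd are trans on the seven-membered ring. The two pairs are separated by ring A, so neither pair can be relied on to direct the other. The sensitive groups are six phenols, an aryl aldehyde, the benzylic C2–O ether (which can ionise under acid to a quinone-methide-type cation) and the doubly benzylic C–H bonds at Ca and C3. The hard bond is Ca–C4: C4 is meta to both oxygens of ring A and therefore not nucleophilic, and ring E is an electron-poor phenol, so cationic aryl–alkyl bond formation cannot make this crowded centre. The strategy rests on the Ca–Cd unit being a 1,1,2,2-tetraarylethane whose aryl groups end up trans on the ring. That pattern corresponds to anti addition of two aryl groups across an E-alkenylboron, with boron left on Cd to serve the final ring closure.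

## Retrosynthetic reasoning

**Protecting groups (28 ⇐ 27 ⇐ 26).** The key step uses an aryllithium, so every phenol is carried as a methyl ether and the aldehyde as a dioxolane. Going backwards, 28 comes from hexamethyl ether aldehyde 27 by Lewis-acid ether cleavage, and 27 from acetal 26 by mild aqueous acid. Methyl ethers are chosen because they are inert to organolithium, palladium, nickel and radical conditions alike.

**Seven-membered ring (26 ⇐ 25).** The Cd–C2(ring B) bond is cut. This is the one ring bond that can be formed from the boron atom left on Cd by the key step. The forward reaction is an intramolecular arylation of the secondary benzylic boronate of 25 at the ring B chloride. It must proceed with retention at Cd so that the anti relationship set in the key step becomes the trans diaryl arrangement.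

**Ca and Cd (25 ⇐ 13 + 21 + 23).** The Ca–C4(ring A) and Cd–aryl bonds are cut together. The pieces are dihydrobenzofuran C4 triflate 13, the E-styrenyl boronic ester 21 of ring E, and 4-methoxyphenyllithium 23 (from bromide 22), joined through ate complex 24. Cutting here places the cross-coupling at the non-nucleophilic C4, brings rings A and E in intact, and lets a chiral palladium catalyst set both new stereocentres independently of C2 and C3. The boron ligand is the bulky mac diol (19) rather than pinacol, because β-substituted alkenyl pinacol ate complexes tend to transfer the alkenyl group directly to palladium instead of undergoing the metallate shift.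

**Ring B at C3 (13 ⇐ 12 ⇐ 11 ⇐ 6 + 8).** The triflate comes from phenol 12 and this from benzyl ether 11. The C3–ring B bond of 11 is cut to the redox-active ester 6 and aryl bromide 8, which is used as its zinc reagent 10 (via 9). The forward decarboxylative arylation passes through a planar C3 radical, so the aryl group enters anti to the C2 aryl group and the trans relationship is set by C2. The chlorine that later serves the ring closure is already on 8, because no late halogenation could distinguish ring B from the equally electron-rich ring A.

**Dihydrobenzofuran (6 ⇐ 5 ⇐ 4 ⇐ 3 ⇐ 2 ⇐ 1).** Ester 4 is traced to flavanone 3 by an oxidative 1,2-aryl shift that contracts the pyranone. This brings C2 from the chiral pool in (2S)-naringenin 1. The chelated 5-hydroxyl of 1 is the one phenol that reacts last, which separates it from the other two: they are methylated first (2), and the 5-hydroxyl is then benzylated (3) so that it can later be released alone and turned into the triflate.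

**Small fragments (8 ⇐ 7; 21 ⇐ 17 + 19; 17 ⇐ 15 ⇐ 14; 19 ⇐ 18).** Bromide 8 is the monochlorination product of 7, para to one methoxy group. Boronate 21 comes from syn hydroboration of alkyne 17 (which fixes the E geometry) followed by exchange onto diol 19. Alkyne 17 comes from acetal 15 of aldehyde 14 by alkynylation, and diol 19 from dione 18.

## Alternatives that were turned down

**Alternative 1:** The seven-membered ring would be made by inserting an aryne into the C1–C2 bond of an indanone. The indanone β-ketoester A2 (ring B, Cd and its aryl group already present) would react with the 3,5-dimethoxybenzyne released by fluoride from silyl triflate A3. The α-carbon attacks the aryne carbon remote from the flanking methoxy group, the aryl anion closes onto the ketone, and fragmentation of the cyclobutoxide gives dibenzocycloheptenone A1. In favour: the ring is formed together with two C–C bonds in a known acyl-alkylation manifold, regiochemistry is fixed by the methoxy group, and the closure is more dependable than the final ring closure of the chosen route. Against: A1 has only a methyl ester where ring E must stand and a ketone where C3, C2 and the whole dihydrofuran must be built. Ring E would have to be installed at an epimerisable centre. C3 and C2 would have to be created late on a flexible seven-membered ring next to a diaryl ketone flanked by two ortho substituents, with nothing to control them relative to Ca and Cd. The absolute configuration would rest on an enantioenriched A2 that itself needs an asymmetric synthesis. The chosen strategy is weaker on ring closure but brings rings A and E in complete, takes C2 and C3 from the chiral pool and sets Ca and Cd by catalyst, so no stereocentre has to be made on the finished carbocycle.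

**Alternative 2:** Both rings would be closed in one oxidative operation. Anodic oxidation of stilbene phenol A5 would place a radical on the stilbene carbon next to ring B. This carbon bonds to an ortho carbon of the tethered resorcinol ring A (seven-membered ring), and a ring A hydroxyl then adds to the resulting quinone methide at C2 (dihydrofuran), giving A4. In favour: two rings and two stereocentres (C3, C2) in one metal-free step with the reacting phenols unprotected. On end-game economy it is stronger than the chosen route. Against: A5 still contains the Ca–Cd tetraaryl unit, so the enantioselective construction that the chosen key step provides is needed anyway. The phenoxyl radical can also couple intermolecularly or through oxygen. The free resorcinol of ring A and the phenols of A4 are oxidised at similar potentials. The configuration at C3 would be set by a remote Ca/Cd pair across a forming medium ring. The chosen strategy gives up the cascade for bond formations whose regiochemistry is unambiguous, and for C2 and C3 of known configuration.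

**Alternative 3:** Here the oxidative ring contraction of the naringenin-derived flavanone 3 is the central event. A trivalent iodine oxidant in an acidic orthoester medium attacks the enol ether at C3, ring A migrates from C4 to C3, and the old C4 leaves the ring as the ester of A6. In favour: cheap chiral pool, a well-known rearrangement, C2 carried over and C3 obtained trans. In precedent and robustness it is stronger than the conjunctive coupling. Against: taken as the key step it solves only the dihydrobenzofuran. Ca, Cd, ring E and the seven-membered ring remain, and the missing Ca–C4 bond cannot be made by the cationic chemistry that usually follows such intermediates, because C4 is not nucleophilic. The transformation is kept in the chosen route as step 3 (A6 is the same compound as 4), and the catalyst-controlled three-component coupling is added for the half of the molecule it does not address.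

Key step: step 14

Remark (assumption): (2S)-naringenin of high enantiomeric purity is taken as the commercial material.
Remark (assumption): the sense of induction of the ferrocenyl bisphosphine is assumed to carry over from simpler alkenylboron ate complexes; if the alkene face proves opposite, the mirror-image ligand is used.
Abbreviation: mac diol = cis-1,2-dimethylacenaphthene-1,2-diol (19); B(mac) = its cyclic boronic ester.

## Route

Step 1
Reactants: 1 (2S)-naringenin
Product: 2 (2S)-5-hydroxy-7-methoxy-2-(4-methoxyphenyl)-2,3-dihydro-4H-chromen-4-one
Conditions: Me3SiCHN2, i-Pr2NEt, MeOH/MeCN, rt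
Reagents that add atoms: (trimethylsilyl)diazomethane, C[Si](C)(C)C=[N+]=[N-]
Why: O-methylation of the two acidic phenols by a diazoalkane; the hydrogen-bonded 5-hydroxyl is the least reactive and should remain. The conditions are too weakly basic to open the flavanone to the chalcone, so C2 keeps its configuration.

Step 2
Reactants: 2 (2S)-5-hydroxy-7-methoxy-2-(4-methoxyphenyl)-2,3-dihydro-4H-chromen-4-one
Product: 3 (2S)-5-(benzyloxy)-7-methoxy-2-(4-methoxyphenyl)-2,3-dihydro-4H-chromen-4-one
Conditions: BnBr, Ag2O, CH2Cl2, rt, dark
Reagents that add atoms: benzyl bromide, BrCc1ccccc1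
Why: Williamson-type benzylation with halophilic assistance by Ag2O, chosen over hot carbonate to avoid enolisation at C3 and retro-oxa-Michael opening, which would racemise C2. Benzyl is stable to the acid, oxidant and nickel chemistry that follow and can later be removed in the presence of the methyl ethers.

Step 3
Reactants: 3 (2S)-5-(benzyloxy)-7-methoxy-2-(4-methoxyphenyl)-2,3-dihydro-4H-chromen-4-one
Product: 4 methyl (2S,3S)-4-(benzyloxy)-6-methoxy-2-(4-methoxyphenyl)-2,3-dihydro-1-benzofuran-3-carboxylate (2,3-trans)
Conditions: PhI(OAc)2, HC(OMe)3, H2SO4 (cat.), rt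
Reagents that add atoms: trimethyl orthoformate, COC(OC)OC; water (work-up), O
Why: Oxidative ring contraction of a flavanone: the enol ether formed in the orthoformate is attacked at C3 by trivalent iodine, and the electron-rich ring A migrates from C4 to C3 as iodobenzene leaves, so the old C4 becomes the ester carbon. C2 is not involved and keeps its configuration; C3 is expected trans to the C2 aryl group, the more stable arrangement.

Step 4
Reactants: 4 methyl (2S,3S)-4-(benzyloxy)-6-methoxy-2-(4-methoxyphenyl)-2,3-dihydro-1-benzofuran-3-carboxylate
Product: 5 (2S,3S)-4-(benzyloxy)-6-methoxy-2-(4-methoxyphenyl)-2,3-dihydro-1-benzofuran-3-carboxylic acid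
Conditions: Me3SnOH, 1,2-dichloroethane, 80 °C; then 1 M HCl work-up
Reagents that add atoms: trimethyltin hydroxide, C[Sn](C)(C)O
Why: Near-neutral ester cleavage by Me3SnOH. Alkaline hydrolysis is avoided because the C3 ester enolate can expel the C2 aryloxide and open the ring, which would destroy C2.

Step 5
Reactants: 5 (2S,3S)-4-(benzyloxy)-6-methoxy-2-(4-methoxyphenyl)-2,3-dihydro-1-benzofuran-3-carboxylic acid
Product: 6 1,3-dioxoisoindolin-2-yl (2S,3S)-4-(benzyloxy)-6-methoxy-2-(4-methoxyphenyl)-2,3-dihydro-1-benzofuran-3-carboxylate
Conditions: N-hydroxyphthalimide, N,N'-diisopropylcarbodiimide, CH2Cl2, rt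
Reagents that add atoms: N-hydroxyphthalimide, O=C1c2ccccc2C(=O)N1O
Why: Carbodiimide esterification gives the redox-active ester; no amine base is added, so the activated C3–H is not deprotonated.

Step 6
Reactants: 7 1-bromo-3,5-dimethoxybenzene
Product: 8 1-bromo-2-chloro-3,5-dimethoxybenzene
Conditions: N-chlorosuccinimide, MeCN, rt
Reagents that add atoms: N-chlorosuccinimide, O=C1CCC(=O)N1Cl
Why: Electrophilic aromatic chlorination; attack para to one methoxy group (C2, two equivalent sites) should be preferred over the crowded position between the two methoxy groups, and any 4-chloro isomer is separated.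

Step 7
Reactants: 6 1,3-dioxoisoindolin-2-yl (2S,3S)-4-(benzyloxy)-6-methoxy-2-(4-methoxyphenyl)-2,3-dihydro-1-benzofuran-3-carboxylate; 8 1-bromo-2-chloro-3,5-dimethoxybenzene
Product: 11 (2S,3R)-4-(benzyloxy)-3-(2-chloro-3,5-dimethoxyphenyl)-6-methoxy-2-(4-methoxyphenyl)-2,3-dihydro-1-benzofuran (2,3-trans), via arylmagnesium chloride 9 (not isolated), via arylzinc chloride 10 (not isolated)
Conditions: 8, i-PrMgCl·LiCl, THF, 0 °C to rt; ZnCl2; then 6, NiCl2(MeOCH2CH2OMe) (cat.), 4,4'-di-tert-butyl-2,2'-bipyridine (cat.), THF/DMF, rt
Reagents that add atoms: none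
Why: Nickel-catalysed decarboxylative Negishi-type arylation of a redox-active ester: electron transfer releases CO2 and a benzylic C3 radical, which is captured by aryl-nickel and coupled. The radical is planar, so the aryl group should enter anti to the C2 aryl group and give the trans product (the descriptor at C3 changes to R only because chlorine raises the priority of ring B). Bromine–magnesium exchange is selective for C–Br, and the ortho-chloro arylzinc does not eliminate to an aryne at these temperatures.

Step 8
Reactants: 11 (2S,3R)-4-(benzyloxy)-3-(2-chloro-3,5-dimethoxyphenyl)-6-methoxy-2-(4-methoxyphenyl)-2,3-dihydro-1-benzofuran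
Product: 12 (2S,3R)-3-(2-chloro-3,5-dimethoxyphenyl)-6-methoxy-2-(4-methoxyphenyl)-2,3-dihydro-1-benzofuran-4-ol
Conditions: H2 (1 atm), 10% Pd/C, EtOAc, rt
Reagents that add atoms: none
Why: Hydrogenolysis of an aryl benzyl ether; in neutral ethyl acetate without base the chloride, shielded by two ortho substituents, and the cyclic benzylic C2–O bond should react much more slowly, and the reaction is stopped at full conversion.

Step 9
Reactants: 12 (2S,3R)-3-(2-chloro-3,5-dimethoxyphenyl)-6-methoxy-2-(4-methoxyphenyl)-2,3-dihydro-1-benzofuran-4-ol
Product: 13 (2S,3R)-3-(2-chloro-3,5-dimethoxyphenyl)-6-methoxy-2-(4-methoxyphenyl)-2,3-dihydro-1-benzofuran-4-yl trifluoromethanesulfonate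
Conditions: Tf2O, pyridine, CH2Cl2, 0 °C
Reagents that add atoms: trifluoromethanesulfonic anhydride, O=S(=O)(OS(=O)(=O)C(F)(F)F)C(F)(F)F
Why: O-sulfonylation of the only free phenol turns the non-nucleophilic C4 position into a cross-coupling electrophile.

Step 10
Reactants: 14 3-bromo-4-methoxybenzaldehyde
Product: 15 2-(3-bromo-4-methoxyphenyl)-1,3-dioxolane
Conditions: HOCH2CH2OH, p-TsOH (cat.), toluene, reflux, Dean–Stark
Reagents that add atoms: ethylene glycol, OCCO
Why: Acetalisation protects the aldehyde against the aryllithium of step 14; the cyclic acetal is chosen over the dimethyl acetal because it withstands chromatography better on this electron-rich ring.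

Step 11
Reactants: 15 2-(3-bromo-4-methoxyphenyl)-1,3-dioxolane
Product: 17 2-(3-ethynyl-4-methoxyphenyl)-1,3-dioxolane, via silylalkyne 16 (not isolated)
Conditions: Me3SiC≡CH, PdCl2(PPh3)2 (cat.), CuI (cat.), Et3N, 70 °C; then K2CO3 (cat.), MeOH, rt
Reagents that add atoms: trimethylsilylacetylene, C#C[Si](C)(C)C
Why: Sonogashira coupling followed by methanolysis of the C–Si bond; the acetal is stable to both basic stages.

Step 12
Reactants: 18 acenaphthylene-1,2-dione
Product: 19 cis-1,2-dimethyl-1,2-dihydroacenaphthylene-1,2-diol (meso, 1R,2S; mac diol)
Conditions: MeMgBr (excess), THF, 0 °C to rt; aqueous work-up; crystallisation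
Reagents that add atoms: methylmagnesium bromide, C[Mg]Br
Why: Double Grignard addition to the 1,2-dione. Only the cis diol can form a cyclic boronic ester, and it is separated from any trans isomer by crystallisation.

Step 13
Reactants: 17 2-(3-ethynyl-4-methoxyphenyl)-1,3-dioxolane; 19 mac diol
Product: 21 (E)-2-[5-(1,3-dioxolan-2-yl)-2-methoxyphenyl]ethenylboronic acid mac ester, via catechol alkenylboronate 20 (not isolated)
Conditions: catecholborane, Cy2BH (cat.), THF, rt; then 19, rt
Reagents that add atoms: catecholborane, B1Oc2ccccc2O1
Why: Syn, anti-Markovnikov hydroboration of the terminal alkyne fixes the E geometry; the labile catechol ester then exchanges with the aliphatic diol 19 to give the robust B(mac) ester.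

Step 14
Reactants: 22 4-bromoanisole; 21 (E)-2-[5-(1,3-dioxolan-2-yl)-2-methoxyphenyl]ethenylboronic acid mac ester; 13 (2S,3R)-3-(2-chloro-3,5-dimethoxyphenyl)-6-methoxy-2-(4-methoxyphenyl)-2,3-dihydro-1-benzofuran-4-yl trifluoromethanesulfonate
Product: 25 (2S,3R)-3-(2-chloro-3,5-dimethoxyphenyl)-4-[(1R,2S)-1-[5-(1,3-dioxolan-2-yl)-2-methoxyphenyl]-2-(4-methoxyphenyl)-2-[B(mac)]ethyl]-6-methoxy-2-(4-methoxyphenyl)-2,3-dihydro-1-benzofuran, via 4-methoxyphenyllithium 23 (not isolated), via lithium alkenyl(aryl)borate 24 (not isolated)
Conditions: 22, n-BuLi, THF, −78 °C; 21, −78 °C to rt; evaporation, fresh THF; 13, Pd(OAc)2 (cat.), (Rp,Rp)-1,1'-bis[bis(4-methoxy-3,5-dimethylphenyl)phosphino]-2,2'-bis[(S)-(dimethylamino)(phenyl)methyl]ferrocene (cat.), 60 °C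
Reagents that add atoms: none
Why: Bromine–lithium exchange gives 23, which adds to boron of 21 to form the four-coordinate ate complex 24; zerovalent palladium carrying the chiral bisphosphine inserts into the C4–OTf bond of 13 and the resulting cationic divalent aryl-palladium binds the alkene of 24. Binding triggers a 1,2-metallate shift in which the 4-methoxyphenyl group moves from boron to Cd anti-periplanar to the forming Ca–Pd bond, and reductive elimination then joins Ca to C4 with retention, so the two aryl groups are delivered anti across the E-alkene. The closest known reaction type is the palladium-catalysed enantioselective conjunctive cross-coupling of alkenylboron ate complexes with aryl triflates, including β-substituted alkenyl B(mac) esters. No ring is closed. Ca and Cd are created together: their relative configuration follows from the E geometry of 21 and the anti course of the shift, their absolute configuration from the alkene face selected by the ligand-bound palladium. Three selectivities are needed: conjunctive coupling over direct Suzuki–Miyaura transfer of the styrenyl group (secured by the bulky mac diol on boron), triflate over chloride (secured by the better leaving group and by the two ortho substituents that shield the chlorine on ring B), and catalyst over substrate control of the alkene face (C2 and C3 sit on the electrophile, away from the migration terminus, so the ligand is expected to dominate). Exchange with butyllithium leaves 1-bromobutane, which is removed on evaporation, rather than a lithium halide, so no halide ion blocks the open coordination site on palladium.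

Step 15
Reactants: 25 conjunctive-coupling product with B(mac) on Cd and chlorine on ring B
Product: 26 vitisinol B hexamethyl ether 1,3-dioxolane acetal (C2 S, C3 S, Ca R, Cd S; seven-membered ring closed)
Conditions: Pd(OAc)2 (cat.), SPhos (2-dicyclohexylphosphino-2',6'-dimethoxybiphenyl, cat.), Ag2O, THF/H2O, 70 °C
Reagents that add atoms: none
Why: Proposed new method: zerovalent palladium with the electron-rich biarylphosphine should insert into the hindered C–Cl bond of ring B; Ag2O removes chloride and gives an aryl-palladium hydroxide whose Pd–O unit binds the nearby boron, so that Cd is transferred through a closed four-centre transition state on the face boron leaves (retention), and reductive elimination from the eight-membered palladacycle forms the Cd–C2(ring B) bond and the seven-membered ring; β-hydride loss toward Ca is expected to be slowed because the Ca–H bond cannot easily become syn-coplanar with Pd–Cd in the palladacycle. The closest known reaction types are the intermolecular stereoretentive Suzuki–Miyaura coupling of enantioenriched secondary benzylic boronic esters with aryl iodides promoted by Ag2O, and stereospecific couplings of secondary alkylboron reagents with aryl chlorides; the intramolecular case with a secondary benzylic B(mac) ester and an aryl chloride has not been shown.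

Step 16
Reactants: 26 vitisinol B hexamethyl ether 1,3-dioxolane acetal
Product: 27 vitisinol B hexamethyl ether (free aldehyde)
Conditions: 1 M HCl, THF, rt
Reagents that add atoms: water, O
Why: Acetal hydrolysis; the trans dihydrobenzofuran is the more stable isomer and should tolerate dilute acid at room temperature.

Step 17
Reactants: 27 vitisinol B hexamethyl ether
Product: 28 vitisinol B
Conditions: BBr3, CH2Cl2, −78 °C to rt; then H2O
Reagents that add atoms: none
Why: Lewis-acid cleavage of all six aryl methyl ethers. The stereocentres carry no leaving group except C2–O, whose reversible ionisation would return the more stable trans isomer.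

## Compound list

1 | (2S)-naringenin | O=C1C[C@@H](c2ccc(O)cc2)Oc2cc(O)cc(O)c21 | starting material
2 | (2S)-5-hydroxy-7-methoxy-2-(4-methoxyphenyl)-2,3-dihydro-4H-chromen-4-one | O=C1C[C@@H](c2ccc(OC)cc2)Oc2cc(OC)cc(O)c21 | intermediate
3 | (2S)-5-(benzyloxy)-7-methoxy-2-(4-methoxyphenyl)-2,3-dihydro-4H-chromen-4-one | O=C1C[C@@H](c2ccc(OC)cc2)Oc2cc(OC)cc(OCc3ccccc3)c21 | intermediate
4 | methyl (2S,3S)-4-(benzyloxy)-6-methoxy-2-(4-methoxyphenyl)-2,3-dihydro-1-benzofuran-3-carboxylate | O(Cc1ccccc1)c1cc(OC)cc2c1[C@H](C(=O)OC)[C@@H](c1ccc(OC)cc1)O2 | intermediate
5 | (2S,3S)-4-(benzyloxy)-6-methoxy-2-(4-methoxyphenyl)-2,3-dihydro-1-benzofuran-3-carboxylic acid | O(Cc1ccccc1)c1cc(OC)cc2c1[C@H](C(=O)O)[C@@H](c1ccc(OC)cc1)O2 | intermediate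
6 | 1,3-dioxoisoindolin-2-yl (2S,3S)-4-(benzyloxy)-6-methoxy-2-(4-methoxyphenyl)-2,3-dihydro-1-benzofuran-3-carboxylate | O(Cc1ccccc1)c1cc(OC)cc2c1[C@H](C(=O)ON1C(=O)c3ccccc3C1=O)[C@@H](c1ccc(OC)cc1)O2 | intermediate
7 | 1-bromo-3,5-dimethoxybenzene | COc1cc(Br)cc(OC)c1 | starting material
8 | 1-bromo-2-chloro-3,5-dimethoxybenzene | COc1cc(Br)c(Cl)c(OC)c1 | intermediate
9 | (2-chloro-3,5-dimethoxyphenyl)magnesium chloride | COc1cc([Mg]Cl)c(Cl)c(OC)c1 | intermediate (not isolated)
10 | (2-chloro-3,5-dimethoxyphenyl)zinc chloride | COc1cc([Zn]Cl)c(Cl)c(OC)c1 | intermediate (not isolated)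
11 | (2S,3R)-4-(benzyloxy)-3-(2-chloro-3,5-dimethoxyphenyl)-6-methoxy-2-(4-methoxyphenyl)-2,3-dihydro-1-benzofuran | O(Cc1ccccc1)c1cc(OC)cc2c1[C@H](c1cc(OC)cc(OC)c1Cl)[C@@H](c1ccc(OC)cc1)O2 | intermediate
12 | (2S,3R)-3-(2-chloro-3,5-dimethoxyphenyl)-6-methoxy-2-(4-methoxyphenyl)-2,3-dihydro-1-benzofuran-4-ol | Oc1cc(OC)cc2c1[C@H](c1cc(OC)cc(OC)c1Cl)[C@@H](c1ccc(OC)cc1)O2 | intermediate
13 | (2S,3R)-3-(2-chloro-3,5-dimethoxyphenyl)-6-methoxy-2-(4-methoxyphenyl)-2,3-dihydro-1-benzofuran-4-yl trifluoromethanesulfonate | O=S(=O)(Oc1cc(OC)cc2c1[C@H](c1cc(OC)cc(OC)c1Cl)[C@@H](c1ccc(OC)cc1)O2)C(F)(F)F | intermediate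
14 | 3-bromo-4-methoxybenzaldehyde | COc1ccc(C=O)cc1Br | starting material
15 | 2-(3-bromo-4-methoxyphenyl)-1,3-dioxolane | COc1ccc(C2OCCO2)cc1Br | intermediate
16 | {[5-(1,3-dioxolan-2-yl)-2-methoxyphenyl]ethynyl}trimethylsilane | COc1ccc(C2OCCO2)cc1C#C[Si](C)(C)C | intermediate (not isolated)
17 | 2-(3-ethynyl-4-methoxyphenyl)-1,3-dioxolane | COc1ccc(C2OCCO2)cc1C#C | intermediate
18 | acenaphthylene-1,2-dione | O=C1C(=O)c2cccc3cccc1c23 | starting material
19 | cis-1,2-dimethyl-1,2-dihydroacenaphthylene-1,2-diol (mac diol) | O[C@]1(C)c2cccc3cccc(c23)[C@]1(C)O | intermediate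
20 | 2-[(E)-2-[5-(1,3-dioxolan-2-yl)-2-methoxyphenyl]ethenyl]-1,3,2-benzodioxaborole | COc1ccc(C2OCCO2)cc1/C=C/B1Oc2ccccc2O1 | intermediate (not isolated)
21 | (E)-2-[5-(1,3-dioxolan-2-yl)-2-methoxyphenyl]ethenylboronic acid mac ester | COc1ccc(C2OCCO2)cc1/C=C/B1O[C@]2(C)c3cccc4cccc(c34)[C@]2(C)O1 | intermediate
22 | 4-bromoanisole | COc1ccc(Br)cc1 | starting material
23 | 4-methoxyphenyllithium | [Li]c1ccc(OC)cc1 | intermediate (not isolated)
24 | lithium [(E)-2-[5-(1,3-dioxolan-2-yl)-2-methoxyphenyl]ethenyl](4-methoxyphenyl)borate of the mac diol (configuration at boron not defined) | [Li+].COc1ccc(C2OCCO2)cc1/C=C/[B-]1(c2ccc(OC)cc2)O[C@]2(C)c3cccc4cccc(c34)[C@]2(C)O1 | intermediate (not isolated)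
25 | (2S,3R)-3-(2-chloro-3,5-dimethoxyphenyl)-4-[(1R,2S)-1-[5-(1,3-dioxolan-2-yl)-2-methoxyphenyl]-2-(4-methoxyphenyl)-2-[B(mac)]ethyl]-6-methoxy-2-(4-methoxyphenyl)-2,3-dihydro-1-benzofuran | COc1ccc(C2OCCO2)cc1[C@H]([C@H](B1O[C@]2(C)c3cccc4cccc(c34)[C@]2(C)O1)c1ccc(OC)cc1)c1cc(OC)cc2c1[C@H](c1cc(OC)cc(OC)c1Cl)[C@@H](c1ccc(OC)cc1)O2 | intermediate
26 | vitisinol B hexamethyl ether 1,3-dioxolane acetal (C2 S, C3 S, Ca R, Cd S) | O1CCOC1c1ccc(OC)c([C@H]2c3cc(OC)cc4c3[C@H](c3cc(OC)cc(OC)c3[C@@H]2c2ccc(OC)cc2)[C@@H](c2ccc(OC)cc2)O4)c1 | intermediate
27 | vitisinol B hexamethyl ether (C2 S, C3 S, Ca R, Cd S) | O=Cc1ccc(OC)c([C@H]2c3cc(OC)cc4c3[C@H](c3cc(OC)cc(OC)c3[C@@H]2c2ccc(OC)cc2)[C@@H](c2ccc(OC)cc2)O4)c1 | intermediate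
28 | vitisinol B (C2 S, C3 S, Ca R, Cd S) | O=Cc1ccc(O)c([C@H]2c3cc(O)cc4c3[C@H](c3cc(O)cc(O)c3[C@@H]2c2ccc(O)cc2)[C@@H](c2ccc(O)cc2)O4)c1 | target

## Step count and least certain steps

Total: 17 steps. Longest linear sequence: 12 steps from 1 (steps 1–5, 7–9, 14–17).

**Step 15 (proposed new method).** The most likely failures are slow transmetallation of the hindered B(mac) group, which would let protodeboronation or β-hydride elimination toward Ca take over, and transmetallation with inversion under the electron-rich ligand needed for the chloride, which would give the Cd epimer. Fallback with known chemistry, from 25 to 27: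
- The C–B bond is oxidised with retention (NaBO3·4H2O, THF/H2O) to the Cd alcohol F1.
- The chlorine is removed by hydrogenolysis (H2, 10% Pd/C, Et3N, EtOAc/MeOH; the amine moderates benzylic C–O cleavage) to give the dechlorinated alcohol F2.
- p-TsOH·H2O in CH2Cl2 then ionises the 4-methoxybenzylic alcohol. The cation is captured by the free ortho position of the 3,5-dimethoxyphenyl ring B in a Friedel–Crafts closure of the seven-membered ring, and the acetal is hydrolysed at the same time, arriving at 27.
- In this fallback Cd is set by the ring (aryl trans to ring E) and not by the catalyst; Ca remains catalyst-derived.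

**Step 14 (key step).** The triflate carries a bulky ortho substituent, so oxidative addition, alkene binding and reductive elimination at the crowded Ca may be slow enough for direct styrenyl transfer or protodeboronation to compete. A mismatch between substrate and ligand could also erode facial selectivity. Fallback, from 13 to 25: rings A and E exchange roles, so that the unhindered ring E bromide 15 becomes the electrophile.
- Triflate 13 is ethynylated (tributyl(ethynyl)stannane, Pd(PPh3)4, LiCl, dioxane, 90 °C) to the C4 alkyne F3.
- Rhodium-catalysed trans-hydroboration ([Rh(cod)Cl]2, P(i-Pr)3, Et3N, catecholborane) gives the Z-alkenyl catechol boronate F4, which is exchanged with 19 to the Z-alkenyl B(mac) ester F5.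
- Addition of 23 gives the ate complex F6, which is coupled with 15 under Pd(OAc)2 and the ferrocenyl bisphosphine (enantiomer chosen for the required face) with KOTf as halide scavenger to give 25.
- Anti addition across the Z-alkene leads to the same diastereomer as anti addition across the E-alkene of 21, because the pre-installed and incoming aryl groups at Ca are interchanged.

**Step 7.** The ortho-chloro arylzinc may transmetallate sluggishly, and low-valent nickel may begin to insert into C–Cl bonds, so that reduction or dimerisation of the C3 radical wins. Fallback, from 5 and 8 to 11: the acid 5 is coupled directly with bromide 8 by photoredox/nickel dual catalysis ([Ir(dF(CF3)ppy)2(dtbbpy)]PF6, NiCl2(MeOCH2CH2OMe), 4,4'-di-tert-butyl-2,2'-bipyridine, Cs2CO3, DMF, blue light). The radical is then made by oxidation of the carboxylate and the aryl group enters as an electrophile, so no ortho-chloro arylmetal is prepared. No new compound arises (F0).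

**Step 8.** Hydrogenolysis may not stop at the benzyl ether; loss of chlorine or opening of the benzylic C2–O bond would spoil the material. Fallback, from 11 to 12: Lewis-acid debenzylation with BCl3 and pentamethylbenzene as cation scavenger (CH2Cl2, −78 °C). This cleaves the benzyl ether without hydrogen or palladium and leaves the methyl ethers. No new compound arises (F0).

**Step 17.** Six ether cleavages under a strong Lewis acid may be accompanied by ionisation at C2 with skeletal change, or by side reactions at the aldehyde, and the electron-poor ring E ether may lag behind. Fallback, from 26 to 28: nucleophilic demethylation with NaSEt in DMF at 130 °C on the acetal-protected stage gives the hexaphenol acetal F7. Mild acid (1 M HCl, THF, rt) then releases the aldehyde to give 28.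

## Further compounds

F1 | step 15 | Cd alcohol from oxidation of 25 (chlorine and acetal retained, configuration as in 25) | COc1ccc(C2OCCO2)cc1[C@H]([C@H](O)c1ccc(OC)cc1)c1cc(OC)cc2c1[C@H](c1cc(OC)cc(OC)c1Cl)[C@@H](c1ccc(OC)cc1)O2
F2 | step 15 | dechlorinated Cd alcohol | COc1ccc(C2OCCO2)cc1[C@H]([C@H](O)c1ccc(OC)cc1)c1cc(OC)cc2c1[C@H](c1cc(OC)cc(OC)c1)[C@@H](c1ccc(OC)cc1)O2
F3 | step 14 | (2S,3R)-3-(2-chloro-3,5-dimethoxyphenyl)-4-ethynyl-6-methoxy-2-(4-methoxyphenyl)-2,3-dihydro-1-benzofuran | C#Cc1cc(OC)cc2c1[C@H](c1cc(OC)cc(OC)c1Cl)[C@@H](c1ccc(OC)cc1)O2
F4 | step 14 | Z-alkenyl catechol boronate of the dihydrobenzofuran | c1(/C=C\B3Oc4ccccc4O3)cc(OC)cc2c1[C@H](c1cc(OC)cc(OC)c1Cl)[C@@H](c1ccc(OC)cc1)O2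
F5 | step 14 | Z-alkenyl B(mac) ester of the dihydrobenzofuran | c1(/C=C\B3O[C@]4(C)c5cccc6cccc(c56)[C@]4(C)O3)cc(OC)cc2c1[C@H](c1cc(OC)cc(OC)c1Cl)[C@@H](c1ccc(OC)cc1)O2
F6 | step 14 | lithium Z-alkenyl(4-methoxyphenyl)borate of the mac diol | [Li+].c1(/C=C\[B-]3(c4ccc(OC)cc4)O[C@]5(C)c6cccc7cccc(c67)[C@]5(C)O3)cc(OC)cc2c1[C@H](c1cc(OC)cc(OC)c1Cl)[C@@H](c1ccc(OC)cc1)O2
F0 | step 7 | none | none
F0 | step 8 | none | none
F7 | step 17 | vitisinol B 1,3-dioxolane acetal (hexaphenol) | O1CCOC1c1ccc(O)c([C@H]2c3cc(O)cc4c3[C@H](c3cc(O)cc(O)c3[C@@H]2c2ccc(O)cc2)[C@@H](c2ccc(O)cc2)O4)c1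
A1 | alternative 1 | dibenzocycloheptenone with methyl ester on Ca and 4-methoxyphenyl on Cd | COC(=O)[C@H]2c3cc(OC)cc(OC)c3C(=O)c3cc(OC)cc(OC)c3[C@@H]2c2ccc(OC)cc2
A2 | alternative 1 | methyl 4,6-dimethoxy-3-(4-methoxyphenyl)-1-oxo-2,3-dihydro-1H-indene-2-carboxylate | COC(=O)C1C(=O)c2cc(OC)cc(OC)c2[C@@H]1c1ccc(OC)cc1
A3 | alternative 1 | 3,5-dimethoxy-2-(trimethylsilyl)phenyl trifluoromethanesulfonate | COc1cc(OC)c([Si](C)(C)C)c(OS(=O)(=O)C(F)(F)F)c1
A4 | alternative 2 | tetramethyl ether of the target with free ring A and C2-aryl phenols | O=Cc1ccc(OC)c([C@H]2c3cc(O)cc4c3[C@H](c3cc(OC)cc(OC)c3[C@@H]2c2ccc(OC)cc2)[C@@H](c2ccc(O)cc2)O4)c1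
A5 | alternative 2 | open stilbene phenol precursor with tethered resorcinol ring A | O=Cc1ccc(OC)c([C@H]([C@@H](c2ccc(OC)cc2)c2c(OC)cc(OC)cc2/C=C/c2ccc(O)cc2)c2cc(O)cc(O)c2)c1
A6 | alternative 3 | methyl trans-4-benzyloxy-6-methoxy-2-(4-methoxyphenyl)-2,3-dihydrobenzofuran-3-carboxylate (identical with 4) | c1(OCc2ccccc2)cc(OC)cc2c1[C@H](C(=O)OC)[C@@H](c1ccc(OC)cc1)O2
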